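**Retrosynthetic overview**
- The plan rests on this feature: pyrrole C2 and C5 each carry one exocyclic oxidised carbon (the ketone C=O on C2, the CH2OH carbon on C5), while C3 and C4 carry only hydrogen. This maps onto symmetrical dimethyl 1H-pyrrole-2,5-dicarboxylate.
- Last C–C bond: Weinreb ketone synthesis between a 5-(silyloxymethyl)pyrrole-2-carboxamide and 15-methylhexadecylmagnesium bromide. The chain comes from 12-bromododecan-1-ol and 3-methylbutylmagnesium bromide by copper-catalysed coupling.
- The two equivalent esters are told apart by monosaponification; the free acid becomes CH2OH, the remaining ester becomes the ketone.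
- The pyrrole ring arises by reductive ring contraction (Zn/AcOH) of dimethyl pyridazine-3,6-dicarboxylate.
- The diazine ring is made first, by inverse-demand [4+2] cycloaddition of dimethyl 1,2,4,5-tetrazine-3,6-dicarboxylate (from two molecules of ethyl diazoacetate) with ethyl vinyl ether, with loss of N2 and ethanol. Ring order: dihydrotetrazine, tetrazine, 1,2-diazine, pyrrole.

Key step: step 5

Remark: the target has no stereocentre, so no stereocontrol is needed; the dihydrotetrazines 2–4 are drawn as the 1,4-dihydro tautomers.

**Route**

Step 1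
Reactants: 1 ethyl diazoacetate (2 equiv; two molecules combine)
Product: 2 disodium 1,4-dihydro-1,2,4,5-tetrazine-3,6-dicarboxylate
Conditions: NaOH (excess), H2O, 60–80 °C, slow addition of 1; precipitate from EtOH
Reagents that add atoms: ethyl diazoacetate (second molecule of 1), CCOC(=O)C=[N+]=[N-]; sodium hydroxide (2 equiv), [Na+].[OH-].[Na+].[OH-]
Why: Base-induced head-to-tail dimerisation joins the terminal nitrogen of each of two diazoacetate molecules to the diazo carbon of the other, closing the six-membered dihydrotetrazine through two new C–N bonds, while two equivalents of hydroxide saponify both ethyl esters, so the disodium salt should separate from the aqueous base.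

Step 2
Reactants: 2 disodium 1,4-dihydro-1,2,4,5-tetrazine-3,6-dicarboxylate
Product: 3 1,4-dihydro-1,2,4,5-tetrazine-3,6-dicarboxylic acid
Conditions: conc. HCl, H2O/ice, 0 °C
Reagents that add atoms: none
Why: Plain acid–base protonation of the dicarboxylate at 0 °C should precipitate the free diacid before decarboxylation can compete.

Step 3
Reactants: 3 1,4-dihydro-1,2,4,5-tetrazine-3,6-dicarboxylic acid
Product: 4 dimethyl 1,4-dihydro-1,2,4,5-tetrazine-3,6-dicarboxylate
Conditions: SOCl2, MeOH, −30 °C → 40 °C
Reagents that add atoms: methanol (2 equiv), CO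
Why: Fischer-type esterification driven by HCl generated in situ from SOCl2 and methanol converts both acids to methyl esters without touching the dihydrotetrazine ring.

Step 4
Reactants: 4 dimethyl 1,4-dihydro-1,2,4,5-tetrazine-3,6-dicarboxylate
Product: 5 dimethyl 1,2,4,5-tetrazine-3,6-dicarboxylate
Conditions: nitrous gases (N2O3 from NaNO2/aq. HCl, external generator), CH2Cl2, 0 °C
Reagents that add atoms: none
Why: Oxidative dehydrogenation of the two N–H bonds by nitrous gases under anhydrous conditions aromatises the ring and avoids hydrolysis of the strongly electrophilic tetrazine diester.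

Step 5
Reactants: 5 dimethyl 1,2,4,5-tetrazine-3,6-dicarboxylate; 6 ethyl vinyl ether
Product: 9 dimethyl pyridazine-3,6-dicarboxylate, via bicyclic adduct 7 (not isolated), via ethoxydihydropyridazine 8 (not isolated)
Conditions: 6 (3 equiv), 1,4-dioxane, 25 °C (N2 evolution); then cat. AcOH, 80 °C
Reagents that add atoms: none
Why: The tetrazine, made electron-poor by four ring nitrogens and two esters, and the electron-rich enol ether combine in a concerted inverse-electron-demand [4+2] cycloaddition across tetrazine C3 and C6, forming both new C–C bonds of bicycle 7 (Carboni–Lindsey reaction; the closest known type is the reaction of this tetrazine diester with enol ethers and silyl enol ethers). Retro-[4+2] loss of N2 from 7 gives the 4,5-dihydro-1,2-diazine 8, which tautomerises to the 1,4-dihydro form and eliminates ethanol to give aromatic 9. The one ring that persists, the six-membered 1,2-diazine, is thus closed by an intermolecular cycloaddition that makes both ring bonds at once, followed by cycloreversion, and not by cyclisation of a tethered chain. The stereocentres of 7 and 8 (the ethoxy-bearing carbon in each) are transient and vanish on aromatisation, so nothing has to be controlled. The step needs only a single cycloaddition and complete elimination: the symmetrical tetrazine offers no regiochemical choice, the product diazine is a far poorer diene than the tetrazine, and the ethoxy group in the dihydrodiazine sits beta to an acidic C–H/N–H so that aromatisation drives its loss.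

Step 6
Reactants: 9 dimethyl pyridazine-3,6-dicarboxylate
Product: 10 dimethyl 1H-pyrrole-2,5-dicarboxylate
Conditions: Zn dust (excess), AcOH, 25 °C
Reagents that add atoms: none
Why: Reductive ring contraction of a 1,2-diazine: Zn/AcOH reduces the ester-flanked diazine, cleaves the N–N bond, and the resulting amino-enamine recloses on the imine carbon with loss of ammonia to give the pyrrole.

Step 7
Reactants: 10 dimethyl 1H-pyrrole-2,5-dicarboxylate
Product: 11 5-(methoxycarbonyl)-1H-pyrrole-2-carboxylic acid
Conditions: KOH (1.0 equiv), MeOH/H2O, 60 °C; then 1 M HCl, 0 °C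
Reagents that add atoms: potassium hydroxide, [K+].[OH-]
Why: Monosaponification with one equivalent of hydroxide should stop after the first ester because the carboxylate formed deactivates the second one through the ring, and acid/base extraction separates the monoacid from recyclable diester.

Step 8
Reactants: 11 5-(methoxycarbonyl)-1H-pyrrole-2-carboxylic acid
Product: 13 methyl 5-(hydroxymethyl)-1H-pyrrole-2-carboxylate, via mixed carbonic anhydride 12 (not isolated)
Conditions: iBuOCOCl, N-methylmorpholine, THF, −15 °C; then NaBH4, H2O, 0 °C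
Reagents that add atoms: none
Why: Mixed-anhydride activation followed by NaBH4 reduction reduces the acid chemoselectively, since borohydride does not touch the conjugated pyrrole methyl ester at 0 °C.

Step 9
Reactants: 13 methyl 5-(hydroxymethyl)-1H-pyrrole-2-carboxylate
Product: 14 methyl 5-({[tri(propan-2-yl)silyl]oxy}methyl)-1H-pyrrole-2-carboxylate
Conditions: iPr3SiCl, imidazole, DMF, 0 °C → rt
Reagents that add atoms: chlorotri(propan-2-yl)silane, CC(C)[Si](Cl)(C(C)C)C(C)C
Why: Imidazole-promoted silyl ether formation is selective for the primary alcohol over the weakly nucleophilic acylpyrrole N–H, and the bulky silyl ether is chosen to survive the basic steps that follow.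

Step 10
Reactants: 14 methyl 5-({[tri(propan-2-yl)silyl]oxy}methyl)-1H-pyrrole-2-carboxylate
Product: 15 5-({[tri(propan-2-yl)silyl]oxy}methyl)-1H-pyrrole-2-carboxylic acid
Conditions: LiOH·H2O, THF/MeOH/H2O, 50 °C; then 1 M HCl to pH 4, 0 °C
Reagents that add atoms: lithium hydroxide, [Li+].[OH-]
Why: Ester saponification (acyl–oxygen cleavage by hydroxide) leaves the triisopropylsilyl ether intact, and acidification only to pH 4 in the cold avoids decarboxylation and silyl loss.

Step 11
Reactants: 15 5-({[tri(propan-2-yl)silyl]oxy}methyl)-1H-pyrrole-2-carboxylic acid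
Product: 16 N-methoxy-N-methyl-5-({[tri(propan-2-yl)silyl]oxy}methyl)-1H-pyrrole-2-carboxamide
Conditions: MeNHOMe·HCl, EDC·HCl, HOBt, iPr2NEt, CH2Cl2, 0 °C → rt
Reagents that add atoms: N,O-dimethylhydroxylamine hydrochloride, CNOC.Cl
Why: Carbodiimide/HOBt amide coupling is routine for pyrrole-2-carboxylic acids with a free N–H and gives the Weinreb amide under near-neutral conditions that the silyl ether tolerates.

Step 12
Reactants: 17 1-bromo-3-methylbutane; 18 12-bromododecan-1-ol
Product: 20 15-methylhexadecan-1-ol, via 3-methylbutylmagnesium bromide 19 (not isolated)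
Conditions: 17 (3 equiv), Mg, THF, 40 °C; then 18, Li2CuCl4 (3 mol %), THF, −20 °C → rt; aq. NH4Cl
Reagents that add atoms: none
Why: Copper-catalysed alkyl–alkyl Grignard cross-coupling: the first equivalent of 19 turns the hydroxyl of 18 into an inert magnesium alkoxide and the cuprate formed in situ displaces the primary bromide.

Step 13
Reactants: 20 15-methylhexadecan-1-ol
Product: 21 1-bromo-15-methylhexadecane
Conditions: CBr4, PPh3, CH2Cl2, 0 °C → rt
Reagents that add atoms: carbon tetrabromide, BrC(Br)(Br)Br
Why: Appel reaction, in which bromide displaces the alkoxyphosphonium at the unhindered primary carbon by SN2.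

Step 14
Reactants: 16 N-methoxy-N-methyl-5-({[tri(propan-2-yl)silyl]oxy}methyl)-1H-pyrrole-2-carboxamide; 21 1-bromo-15-methylhexadecane
Product: 23 16-methyl-1-[5-({[tri(propan-2-yl)silyl]oxy}methyl)-1H-pyrrol-2-yl]heptadecan-1-one, via 15-methylhexadecylmagnesium bromide 22 (not isolated)
Conditions: 21 (3 equiv), Mg, cat. I2, THF, 45 °C; then 16, THF, 0 °C → rt; aq. NH4Cl
Reagents that add atoms: none
Why: Weinreb ketone synthesis: one equivalent of 22 deprotonates the pyrrole N–H, a second adds to the amide to give a magnesium-chelated tetrahedral intermediate that releases the ketone only on work-up, so over-addition is excluded and the silyl ether is untouched.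

Step 15
Reactants: 23 16-methyl-1-[5-({[tri(propan-2-yl)silyl]oxy}methyl)-1H-pyrrol-2-yl]heptadecan-1-one
Product: 24 1-[5-(hydroxymethyl)-1H-pyrrol-2-yl]-16-methylheptadecan-1-one
Conditions: Bu4NF, AcOH, THF, 0 °C → rt
Reagents that add atoms: none
Why: Fluoride-mediated desilylation buffered with acetic acid frees the primary alcohol without base- or acid-induced ionisation of the pyrrol-2-ylcarbinol.

**Compound list**
1 | ethyl diazoacetate | CCOC(=O)C=[N+]=[N-] | starting material
2 | disodium 1,4-dihydro-1,2,4,5-tetrazine-3,6-dicarboxylate | [Na+].[Na+].[O-]C(=O)C1=NNC(C(=O)[O-])=NN1 | intermediate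
3 | 1,4-dihydro-1,2,4,5-tetrazine-3,6-dicarboxylic acid | OC(=O)C1=NNC(C(=O)O)=NN1 | intermediate
4 | dimethyl 1,4-dihydro-1,2,4,5-tetrazine-3,6-dicarboxylate | COC(=O)C1=NNC(C(=O)OC)=NN1 | intermediate
5 | dimethyl 1,2,4,5-tetrazine-3,6-dicarboxylate | COC(=O)c1nnc(C(=O)OC)nn1 | intermediate
6 | ethyl vinyl ether | C=COCC | starting material
7 | dimethyl 7-ethoxy-2,3,5,6-tetraazabicyclo[2.2.2]octa-2,5-diene-1,4-dicarboxylate (racemic, formed in the flask) | COC(=O)C12N=NC(C(=O)OC)(N=N1)C(OCC)C2 | intermediate
8 | dimethyl 4-ethoxy-4,5-dihydropyridazine-3,6-dicarboxylate (racemic, formed in the flask) | COC(=O)C1=NN=C(C(=O)OC)C(OCC)C1 | intermediate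
9 | dimethyl pyridazine-3,6-dicarboxylate | COC(=O)c1ccc(C(=O)OC)nn1 | intermediate
10 | dimethyl 1H-pyrrole-2,5-dicarboxylate | COC(=O)c1ccc(C(=O)OC)[nH]1 | intermediate
11 | 5-(methoxycarbonyl)-1H-pyrrole-2-carboxylic acid | COC(=O)c1ccc(C(=O)O)[nH]1 | intermediate
12 | 5-(methoxycarbonyl)-1H-pyrrole-2-carboxylic 2-methylpropyl carbonic anhydride (formed in the flask) | COC(=O)c1ccc(C(=O)OC(=O)OCC(C)C)[nH]1 | intermediate
13 | methyl 5-(hydroxymethyl)-1H-pyrrole-2-carboxylate | COC(=O)c1ccc(CO)[nH]1 | intermediate
14 | methyl 5-({[tri(propan-2-yl)silyl]oxy}methyl)-1H-pyrrole-2-carboxylate | COC(=O)c1ccc(CO[Si](C(C)C)(C(C)C)C(C)C)[nH]1 | intermediate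
15 | 5-({[tri(propan-2-yl)silyl]oxy}methyl)-1H-pyrrole-2-carboxylic acid | OC(=O)c1ccc(CO[Si](C(C)C)(C(C)C)C(C)C)[nH]1 | intermediate
16 | N-methoxy-N-methyl-5-({[tri(propan-2-yl)silyl]oxy}methyl)-1H-pyrrole-2-carboxamide | CON(C)C(=O)c1ccc(CO[Si](C(C)C)(C(C)C)C(C)C)[nH]1 | intermediate
17 | 1-bromo-3-methylbutane | CC(C)CCBr | starting material
18 | 12-bromododecan-1-ol | OCCCCCCCCCCCCBr | starting material
19 | 3-methylbutylmagnesium bromide (formed in the flask) | CC(C)CC[Mg]Br | intermediate
20 | 15-methylhexadecan-1-ol | CC(C)CCCCCCCCCCCCCCO | intermediate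
21 | 1-bromo-15-methylhexadecane | CC(C)CCCCCCCCCCCCCCBr | intermediate
22 | 15-methylhexadecylmagnesium bromide (formed in the flask) | CC(C)CCCCCCCCCCCCCC[Mg]Br | intermediate
23 | 16-methyl-1-[5-({[tri(propan-2-yl)silyl]oxy}methyl)-1H-pyrrol-2-yl]heptadecan-1-one | CC(C)CCCCCCCCCCCCCCC(=O)c1ccc(CO[Si](C(C)C)(C(C)C)C(C)C)[nH]1 | intermediate
24 | 1-[5-(hydroxymethyl)-1H-pyrrol-2-yl]-16-methylheptadecan-1-one | CC(C)CCCCCCCCCCCCCCC(=O)c1ccc(CO)[nH]1 | target

**Step count and risks**

Total step count: 15. Longest linear sequence: 13 steps (steps 1–11, 14 and 15, from ethyl diazoacetate 1); the side-chain branch (steps 12 and 13) joins at step 14.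

Steps most likely to fail:

Step 5. The sequence may stall after nitrogen loss, with elimination of ethanol from the dihydrodiazine incomplete, or the moisture-sensitive tetrazine may be consumed by adventitious nucleophiles before it meets the enol ether. The fallback sets out from 5 and swaps the aromatisation mode from elimination to cycloreversion. Bicyclo[2.2.1]hepta-2,5-diene serves as the acetylene equivalent in toluene, 25 °C then reflux. Cycloaddition across one of its C=C bonds should give dimethyl 9,10,11,12-tetraazatetracyclo[6.2.2.1(3,6).0(2,7)]trideca-4,9,11-triene-1,8-dicarboxylate F1 (the tetraaza-bridged norbornadiene adduct). This loses N2 to give dimethyl 4a,5,8,8a-tetrahydro-5,8-methanophthalazine-1,4-dicarboxylate F2. A retro-Diels–Alder loss of cyclopentadiene then delivers the aromatic diazine, and the route is rejoined at 9.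

Step 8. Hydride may attack the carbonate carbonyl of the mixed anhydride and return the acid, or the activated N–H pyrrole acyl group may self-condense through a ketene-like species before it is reduced. The fallback sets out from 11 and passes through the aldehyde oxidation level. Steglich-type coupling with ethanethiol (DCC, cat. DMAP, CH2Cl2) should give methyl 5-[(ethylsulfanyl)carbonyl]-1H-pyrrole-2-carboxylate F3. Fukuyama reduction (Et3SiH, Pd/C, acetone, rt) should give methyl 5-formyl-1H-pyrrole-2-carboxylate F4. NaBH4 in MeOH at 0 °C then reduces the aldehyde, and the route is rejoined at 13.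

Step 14. The first equivalent of Grignard reagent turns the pyrrole into its N-magnesio anion, whose delocalisation into the amide may make acyl substitution sluggish, and Wurtz homocoupling during formation of the long-chain Grignard reagent may lower its titre. The fallback sets out from 16 and replaces acyl substitution by aldehyde addition and re-oxidation. LiAlH4 in THF at −20 °C should reduce the Weinreb amide to 5-({[tri(propan-2-yl)silyl]oxy}methyl)-1H-pyrrole-2-carbaldehyde F5. Addition of 22 (2.5 equiv, THF, 0 °C) should give racemic 16-methyl-1-[5-({[tri(propan-2-yl)silyl]oxy}methyl)-1H-pyrrol-2-yl]heptadecan-1-ol F6. The crude carbinol is oxidised at once with MnO2 in CH2Cl2, and the route is rejoined at 23.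

**Further compounds**
F1 | step 5 | dimethyl 9,10,11,12-tetraazatetracyclo[6.2.2.1(3,6).0(2,7)]trideca-4,9,11-triene-1,8-dicarboxylate (exo adduct, transient, configuration not encoded) | COC(=O)C12N=NC(C(=O)OC)(N=N1)C1C3C=CC(C3)C21
F2 | step 5 | dimethyl 4a,5,8,8a-tetrahydro-5,8-methanophthalazine-1,4-dicarboxylate (exo-fused, transient, configuration not encoded) | COC(=O)C1=NN=C(C(=O)OC)C2C3C=CC(C3)C12
F3 | step 8 | methyl 5-[(ethylsulfanyl)carbonyl]-1H-pyrrole-2-carboxylate | CCSC(=O)c1ccc(C(=O)OC)[nH]1
F4 | step 8 | methyl 5-formyl-1H-pyrrole-2-carboxylate | COC(=O)c1ccc(C=O)[nH]1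
F5 | step 14 | 5-({[tri(propan-2-yl)silyl]oxy}methyl)-1H-pyrrole-2-carbaldehyde | O=Cc1ccc(CO[Si](C(C)C)(C(C)C)C(C)C)[nH]1
F6 | step 14 | 16-methyl-1-[5-({[tri(propan-2-yl)silyl]oxy}methyl)-1H-pyrrol-2-yl]heptadecan-1-ol (racemic) | CC(C)CCCCCCCCCCCCCCC(O)c1ccc(CO[Si](C(C)C)(C(C)C)C(C)C)[nH]1
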